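**Retrosynthetic overview**
1. Target 14 ⇒ PMB-protected ester 13 ⇒ alcohol 11 ⇒ oxolane aldehyde 8 + non-8-enyl Grignard reagent (chelation control sets C1′) ⇒ oxolane acetal 6.
2. 6 ⇒ 1,1-dimethoxypropan-2-one 3 + (R)-2-chloroheptanal 2 in one flask: aldol addition (ring C4–C3), boron-chelate syn reduction, then displacement of chloride by the new hydroxyl (ring O1–C2).
3. Enabling feature: in the oxolane (O1, C2 pentyl, C3 hydroxyl, C4 H2, C5 side chain) the atoms O1–C5–C4–C3(OH) form a 1,3-dioxygenated aldol array and C3(OH)–C2(O1) a vicinal dioxygen pair. C3 is therefore a latent aldehyde carbon, C2 its α-carbon carrying a leaving group, and the oxygen on C5 sits at the right distance from C2 for a five-membered closure.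
4. Only one ring, the oxolane, is formed (step 2). The single catalytic stereocentre (C–Cl of 2, step 1) is relayed to C3 (1,2-induction), C5 (1,3-induction), C2 (inversion) and C1′ (chelation).

Key step: step 2

Assumption: ring locants are those given in line 3 and C1′ is the ester-bearing carbon; the catalyst antipode in step 1 that delivers the R chloride is to be fixed by a rotation check on a test batch reduced to 2-chloroheptan-1-ol; compounds 1, 3, 9 and 12 are taken as commercial.

**Route**

Step 1
Reactants: 1 heptanal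
Product: 2 (R)-2-chloroheptanal
Conditions: N-chlorosuccinimide, trans-2,5-diphenylpyrrolidine (10 mol %, antipode giving R), CH2Cl2, 0 °C to rt; short pentane filtration, used at once
Reagents that add atoms: N-chlorosuccinimide, O=C1CCC(=O)N1Cl
Why: Enamine-catalysed asymmetric α-chlorination of an aldehyde, in which the C2-symmetric amine forms an E-enamine screened on one face by a phenyl group, so that electrophilic chlorine should be delivered to the open face and set the C–Cl stereocentre (later ring C2, after inversion).

Step 2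
Reactants: 3 1,1-dimethoxypropan-2-one; 2 (R)-2-chloroheptanal
Product: 6 (2S,3S,5R)-5-(dimethoxymethyl)-2-pentyloxolan-3-ol, via anti ketochlorohydrin 4 (not isolated), via syn chlorodiol 5 (not isolated)
Conditions: LiN(i-Pr)2, THF, −78 °C; 2, −78 °C; AcOH (1 equiv), Et2BOMe, MeOH, then NaBH4, −78 °C; AcOH, MeOH, 90 °C (sealed tube)
Reagents that add atoms: none
Why: The kinetic lithium enolate of 3 (methyl side; the acetal methine is not deprotonated) adds to aldehyde 2 in an aldol addition that forms the ring C4–C3 bond, and a Cornforth-type transition state (C=O and C–Cl dipoles opposed, attack past the hydrogen) should give the 4,5-anti chlorohydrin 4. Exchange of the aldolate onto boron gives a six-membered diethylboron chelate, and external axial hydride delivery (Narasaka–Prasad reduction) should set the C2 carbinol of 5 1,3-syn to its C4 hydroxyl. On heating in acetate-buffered methanol the C2 hydroxyl of 5 should displace chloride at C5 with inversion (intramolecular Williamson-type SN2), which forms the ring O1–C2 bond and closes the oxolane, the only ring, in the 5-exo-tet mode. The closest known reaction types are the lithium enolate aldol of methyl ketones with α-chloro aldehydes, the boron-chelate syn reduction of β-hydroxy ketones and the thermal cycloetherification of chloro diols, here run in one flask. Ring C3 is controlled by the C–Cl stereocentre of 2 (1,2-induction), ring C5 by C3 through the boron chelate (1,3-induction) and ring C2 by stereospecific inversion of the C–Cl centre. The selectivity needed is closure by the distal hydroxyl and not epoxide formation by the vicinal one: with no alkoxide present under neutral buffered conditions the 3-exo-tet path is shut, and the dimethyl acetal only exchanges degenerately in methanol.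

Step 3
Reactants: 6 (2S,3S,5R)-5-(dimethoxymethyl)-2-pentyloxolan-3-ol
Product: 7 (2S,3S,5R)-5-(dimethoxymethyl)-3-[(4-methoxybenzyl)oxy]-2-pentyloxolane
Conditions: NaH, 4-methoxybenzyl chloride, Bu4NI (cat.), THF/DMF, 0 °C to rt
Reagents that add atoms: 4-methoxybenzyl chloride, COc1ccc(CCl)cc1
Why: Williamson etherification of the secondary alkoxide under basic conditions that leave the acetal and all stereocentres untouched, giving an ether that should survive dilute acid, the Grignard reagent and acylation and be removable oxidatively at the end.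

Step 4
Reactants: 7 (2S,3S,5R)-5-(dimethoxymethyl)-3-[(4-methoxybenzyl)oxy]-2-pentyloxolane
Product: 8 (2R,4S,5S)-4-[(4-methoxybenzyl)oxy]-5-pentyloxolane-2-carbaldehyde
Conditions: 2 M aq. HCl, THF, 40 °C; used crude
Reagents that add atoms: water, O
Why: Acid-catalysed acetal hydrolysis through the methoxy-oxocarbenium ion, under which the PMB ether and the oxolane should be stable, with the α-alkoxy aldehyde taken on crude to avoid epimerisation at the formyl-bearing ring carbon.

Step 5
Reactants: 8 (2R,4S,5S)-4-[(4-methoxybenzyl)oxy]-5-pentyloxolane-2-carbaldehyde; 9 9-bromonon-1-ene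
Product: 11 (R)-1-[(2R,4S,5S)-4-[(4-methoxybenzyl)oxy]-5-pentyloxolan-2-yl]dec-9-en-1-ol, via non-8-enylmagnesium bromide 10 (not isolated)
Conditions: 9, Mg, Et2O, rt; 8, MgBr2·OEt2, CH2Cl2, −78 °C, then 10; aq. NH4Cl
Reagents that add atoms: none
Why: Grignard addition under Cram-chelate control, in which magnesium bridges the ring oxygen and the carbonyl oxygen in a five-membered chelate and the nucleophile attacks past the α-hydrogen, away from the ring CH2, which should set C1′ as R (threo to the ring oxygen).

Step 6
Reactants: 11 (R)-1-[(2R,4S,5S)-4-[(4-methoxybenzyl)oxy]-5-pentyloxolan-2-yl]dec-9-en-1-ol; 12 octadecanoyl chloride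
Product: 13 (R)-1-[(2R,4S,5S)-4-[(4-methoxybenzyl)oxy]-5-pentyloxolan-2-yl]dec-9-en-1-yl octadecanoate
Conditions: Et3N, DMAP (cat.), CH2Cl2, 0 °C to rt
Reagents that add atoms: none
Why: DMAP-catalysed acylation through the acylpyridinium ion of the only free hydroxyl (C1′), with no stereocentre touched.

Step 7
Reactants: 13 (R)-1-[(2R,4S,5S)-4-[(4-methoxybenzyl)oxy]-5-pentyloxolan-2-yl]dec-9-en-1-yl octadecanoate
Product: 14 (R)-1-[(2R,4S,5S)-4-hydroxy-5-pentyloxolan-2-yl]dec-9-en-1-yl octadecanoate
Conditions: DDQ, CH2Cl2/pH 7 buffer, 0 °C to rt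
Reagents that add atoms: none
Why: Oxidative cleavage of the PMB ether (benzylic oxidation to an oxocarbenium ion that water hydrolyses), under which the ester, the terminal alkene and the oxolane should be inert, releasing the ring C3 hydroxyl.

**Compound list**
1 | heptanal | CCCCCCC=O | starting material
2 | (R)-2-chloroheptanal | CCCCC[C@@H](Cl)C=O | intermediate
3 | 1,1-dimethoxypropan-2-one | COC(OC)C(C)=O | starting material
4 | (4S,5R)-5-chloro-4-hydroxy-1,1-dimethoxydecan-2-one | COC(OC)C(=O)C[C@H](O)[C@@H](CCCCC)Cl | intermediate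
5 | (2R,4S,5R)-5-chloro-1,1-dimethoxydecane-2,4-diol | COC(OC)[C@H](O)C[C@H](O)[C@@H](CCCCC)Cl | intermediate
6 | (2S,3S,5R)-5-(dimethoxymethyl)-2-pentyloxolan-3-ol | COC(OC)[C@H]1C[C@H](O)[C@H](CCCCC)O1 | intermediate
7 | (2S,3S,5R)-5-(dimethoxymethyl)-3-[(4-methoxybenzyl)oxy]-2-pentyloxolane | COC(OC)[C@H]1C[C@H](OCc2ccc(OC)cc2)[C@H](CCCCC)O1 | intermediate
8 | (2R,4S,5S)-4-[(4-methoxybenzyl)oxy]-5-pentyloxolane-2-carbaldehyde | O=C[C@H]1C[C@H](OCc2ccc(OC)cc2)[C@H](CCCCC)O1 | intermediate
9 | 9-bromonon-1-ene | C=CCCCCCCCBr | starting material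
10 | non-8-enylmagnesium bromide | C=CCCCCCCC[Mg]Br | intermediate
11 | (R)-1-[(2R,4S,5S)-4-[(4-methoxybenzyl)oxy]-5-pentyloxolan-2-yl]dec-9-en-1-ol | C=CCCCCCCC[C@@H](O)[C@H]1C[C@H](OCc2ccc(OC)cc2)[C@H](CCCCC)O1 | intermediate
12 | octadecanoyl chloride | CCCCCCCCCCCCCCCCCC(=O)Cl | starting material
13 | (R)-1-[(2R,4S,5S)-4-[(4-methoxybenzyl)oxy]-5-pentyloxolan-2-yl]dec-9-en-1-yl octadecanoate | C=CCCCCCCC[C@@H](OC(=O)CCCCCCCCCCCCCCCCC)[C@H]1C[C@H](OCc2ccc(OC)cc2)[C@H](CCCCC)O1 | intermediate
14 | (R)-1-[(2R,4S,5S)-4-hydroxy-5-pentyloxolan-2-yl]dec-9-en-1-yl octadecanoate | C=CCCCCCCC[C@@H](OC(=O)CCCCCCCCCCCCCCCCC)[C@H]1C[C@H](O)[C@H](CCCCC)O1 | target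

**Count and risks**
Total step count: 7. Longest linear sequence: 7 steps (1 → 2 → 6 → 7 → 8 → 11 → 13 → 14).

Steps most likely to fail:

Step 2. The 1,3-syn selectivity may erode if hydride reaches the activated dialkoxy ketone before the boron chelate has formed from the lithium aldolate. The chloro aldehyde may be enolised by the enolate, and epoxide closure or acetal exchange may compete during the thermal stage. The fallback sets out from 2 and comes back at 8; it buys ring C5 from the chiral pool and makes the C4–C3 bond with a carbanion already at the alcohol oxidation level. Commercial (S)-3-chloropropane-1,2-diol F1 is silylated at the primary hydroxyl (i-Pr3SiCl, imidazole) to (S)-1-chloro-3-[(triisopropylsilyl)oxy]propan-2-ol F2. Deprotonation with n-BuLi and chlorine–lithium exchange with lithium naphthalenide (LiC10H8) at −78 °C should give lithium (R)-1-lithio-3-[(triisopropylsilyl)oxy]propan-2-olate F3. F3 should add to 2 under Cornforth control to give, after neutralisation with AcOH, (2R,4S,5R)-5-chloro-1-[(triisopropylsilyl)oxy]decane-2,4-diol F4. Heating F4 in buffered methanol should close it with inversion to (2S,3S,5R)-2-pentyl-5-{[(triisopropylsilyl)oxy]methyl}oxolan-3-ol F5. Etherification (NaH, 4-methoxybenzyl chloride) gives {[(2R,4S,5S)-4-[(4-methoxybenzyl)oxy]-5-pentyloxolan-2-yl]methoxy}triisopropylsilane F6, Bu4NF gives [(2R,4S,5S)-4-[(4-methoxybenzyl)oxy]-5-pentyloxolan-2-yl]methanol F7, and Dess–Martin oxidation of F7 leads to 8 without an acidic acetal hydrolysis.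

Step 5. Chelation may be incomplete, so that Felkin–Anh addition competes and lowers the facial selectivity at C1′; the α-alkoxy aldehyde may also epimerise. The fallback sets out from 8 and comes back at 11; it sets C1′ by hydride reduction of a ketone instead of by C–C bond formation. Addition of 10 to 8 in THF without the chelating additive would give 11 mixed with (S)-1-[(2R,4S,5S)-4-[(4-methoxybenzyl)oxy]-5-pentyloxolan-2-yl]dec-9-en-1-ol F8. The mixture is oxidised with Dess–Martin periodinane to 1-[(2R,4S,5S)-4-[(4-methoxybenzyl)oxy]-5-pentyloxolan-2-yl]dec-9-en-1-one F9. LiBH(s-Bu)3 in THF at −78 °C should then reduce F9 under Felkin–Anh control (ring oxygen anti to the incoming hydride) to the threo alcohol 11.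

Step 1. Partial racemisation by enolisation and over-chlorination during enamine catalysis would lower the enantiomeric purity that every later stereocentre inherits. The fallback sets out from 1 and comes back at 2 and makes no new compound; it changes the mode of chlorine delivery from electrophilic to nucleophilic. Under singly-occupied-orbital activation (2-tert-butyl-3,5-dimethylimidazolidin-4-one trifluoroacetate of the antipode giving R, Cu(O2CCF3)2, Na2S2O8, LiCl, MeCN/H2O, 10 °C) the enamine is oxidised by one electron and the radical cation is trapped by chloride, which avoids N-chloro species and the basic free amine that promote racemisation.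

**Further compounds**
F1 | step 2 | (S)-3-chloropropane-1,2-diol | OC[C@H](O)CCl
F2 | step 2 | (S)-1-chloro-3-[(triisopropylsilyl)oxy]propan-2-ol | CC(C)[Si](C(C)C)(C(C)C)OC[C@H](O)CCl
F3 | step 2 | lithium (R)-1-lithio-3-[(triisopropylsilyl)oxy]propan-2-olate | CC(C)[Si](C(C)C)(C(C)C)OC[C@H](O[Li])C[Li]
F4 | step 2 | (2R,4S,5R)-5-chloro-1-[(triisopropylsilyl)oxy]decane-2,4-diol | CC(C)[Si](C(C)C)(C(C)C)OC[C@H](O)C[C@H](O)[C@@H](CCCCC)Cl
F5 | step 2 | (2S,3S,5R)-2-pentyl-5-{[(triisopropylsilyl)oxy]methyl}oxolan-3-ol | CC(C)[Si](C(C)C)(C(C)C)OC[C@H]1C[C@H](O)[C@H](CCCCC)O1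
F6 | step 2 | {[(2R,4S,5S)-4-[(4-methoxybenzyl)oxy]-5-pentyloxolan-2-yl]methoxy}triisopropylsilane | CC(C)[Si](C(C)C)(C(C)C)OC[C@H]1C[C@H](OCc2ccc(OC)cc2)[C@H](CCCCC)O1
F7 | step 2 | [(2R,4S,5S)-4-[(4-methoxybenzyl)oxy]-5-pentyloxolan-2-yl]methanol | OC[C@H]1C[C@H](OCc2ccc(OC)cc2)[C@H](CCCCC)O1
F8 | step 5 | (S)-1-[(2R,4S,5S)-4-[(4-methoxybenzyl)oxy]-5-pentyloxolan-2-yl]dec-9-en-1-ol | C=CCCCCCCC[C@H](O)[C@H]1C[C@H](OCc2ccc(OC)cc2)[C@H](CCCCC)O1
F9 | step 5 | 1-[(2R,4S,5S)-4-[(4-methoxybenzyl)oxy]-5-pentyloxolan-2-yl]dec-9-en-1-one | C=CCCCCCCCC(=O)[C@H]1C[C@H](OCc2ccc(OC)cc2)[C@H](CCCCC)O1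
F0 | step 1 | none | none
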